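**Plan**
- Retrosynthesis: the C4 ketone is taken back to a C4 methyl ether. Ring C is then cut at O1–C2 and C3–C4 into a ring A salicylaldehyde (plus trimethyl orthoformate) and a ring B styrene. The styrene is cut at the aryl–CH2 bond into a bromostyrene and a C10 allylic bromide.
- Enabling feature: O1, C8a, C4a and C4 of ring C (fused to ring A) are the four atoms of an ortho-quinone methide heterodiene. C2–C3 with ring B is a styrene made nucleophilic by the para oxygen at C4'.
- Forward: the side chain is hydrated at C6–C7 at the geranyl acetate stage and joined to ring B by arylcopper alkylation. Ring C, the only ring made, then closes in a three-component hetero-[4+2] with the bis-MOM salicylaldehyde.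
- End game: solvolysis of the C4 methyl ether, oxidation to the ketone, then acid removal of four MOM groups and one TES group.
- Stereochemistry: the E alkene is carried over from geranyl acetate. C2 (S) is set in the cycloaddition by a chiral Brønsted acid counter-anion. The C4 centre formed with it is erased on oxidation.

Key step: step 10

Assumption: the sense of induction of the chiral acid in step 10 cannot be predicted with confidence; it is to be established on the first run by correlation at ketone 22.

**Route**

Step 1
Reactants: 1 5-bromovanillin (3-bromo-4-hydroxy-5-methoxybenzaldehyde)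
Product: 2 3-bromo-4,5-dihydroxybenzaldehyde
Conditions: AlCl3, pyridine, CH2Cl2, reflux; then aq. HCl
Reagents that add atoms: none
Why: Lewis acid-assisted SN2 demethylation, in which AlCl3 chelated between the phenoxide and the ortho methoxy oxygen activates the methyl group for attack by pyridine; this is the standard conversion of vanillins into protocatechualdehydes and leaves the aldehyde and aryl bromide untouched.

Step 2
Reactants: 2 3-bromo-4,5-dihydroxybenzaldehyde
Product: 3 3-bromo-4,5-bis(methoxymethoxy)benzaldehyde
Conditions: MOMCl, i-Pr2NEt, DMF, 0 °C → rt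
Reagents that add atoms: chloromethyl methyl ether (MOMCl), COCCl
Why: O-alkylation of both phenols (Williamson-type acetal formation); MOM is chosen because it later stabilises the ortho-aryllithium by chelation and is removable by mild acid.

Step 3
Reactants: 3 3-bromo-4,5-bis(methoxymethoxy)benzaldehyde
Product: 4 1-bromo-5-ethenyl-2,3-bis(methoxymethoxy)benzene
Conditions: Ph3PCH3Br, KOtBu, THF, 0 °C → rt
Reagents that add atoms: methyltriphenylphosphonium bromide, C[P+](c1ccccc1)(c1ccccc1)c1ccccc1.[Br-]
Why: Wittig methylenation of a non-enolisable aromatic aldehyde; the aryl bromide and MOM acetals are inert to the ylide.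

Step 4
Reactants: 5 geranyl acetate
Product: 7 (2E)-7-hydroxy-3,7-dimethyloct-2-en-1-yl acetate, via organomercurial acetate 6 (not isolated)
Conditions: Hg(OAc)2, THF/H2O (1:1), 0 °C → rt; then NaBH4, 3 M NaOH, 0 °C (brief)
Reagents that add atoms: water, O
Why: Markovnikov oxymercuration–demercuration, in which the electron-rich C6–C7 alkene reacts in preference to the C2–C3 alkene deactivated by the allylic acetate; the transient C6 stereocentre disappears on reduction of the C–Hg bond.

Step 5
Reactants: 7 (2E)-7-hydroxy-3,7-dimethyloct-2-en-1-yl acetate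
Product: 8 (2E)-3,7-dimethyl-7-(triethylsilyloxy)oct-2-en-1-yl acetate
Conditions: TESOTf, 2,6-lutidine, CH2Cl2, −78 → 0 °C
Reagents that add atoms: triethylsilyl trifluoromethanesulfonate (TESOTf), CC[Si](CC)(CC)OS(=O)(=O)C(F)(F)F
Why: silylation of a tertiary alcohol with a silyl triflate and a hindered base; the TES ether masks the acidic OH for the organometallic coupling and the acid-catalysed key step.

Step 6
Reactants: 8 (2E)-3,7-dimethyl-7-(triethylsilyloxy)oct-2-en-1-yl acetate
Product: 9 (2E)-3,7-dimethyl-7-(triethylsilyloxy)oct-2-en-1-ol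
Conditions: K2CO3 (cat.), MeOH, rt
Reagents that add atoms: none
Why: base-catalysed transesterification (methanolysis) of the allylic acetate; a hindered tertiary TES ether is stable to K2CO3 in methanol.

Step 7
Reactants: 9 (2E)-3,7-dimethyl-7-(triethylsilyloxy)oct-2-en-1-ol
Product: 11 (2E)-1-bromo-3,7-dimethyl-7-(triethylsilyloxy)oct-2-ene, via allylic mesylate 10 (not isolated)
Conditions: MsCl, Et3N, THF, −40 °C; then LiBr, THF, 0 °C; used at once
Reagents that add atoms: lithium bromide (LiBr), [Li+].[Br-]
Why: mesylation followed by SN2 displacement with bromide, the standard acid-free preparation of geranyl-type bromides; it keeps the E geometry and spares the TES ether.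

Step 8
Reactants: 4 1-bromo-5-ethenyl-2,3-bis(methoxymethoxy)benzene; 11 (2E)-1-bromo-3,7-dimethyl-7-(triethylsilyloxy)oct-2-ene
Product: 14 triethyl({(6E)-8-[2,3-bis(methoxymethoxy)-5-vinylphenyl]-2,6-dimethyloct-6-en-2-yl}oxy)silane, via aryllithium 12 (not isolated), via arylcopper 13 (not isolated)
Conditions: t-BuLi (2 equiv), Et2O, −78 °C; CuBr·SMe2, −78 → −40 °C; then 11, THF, −78 → 0 °C
Reagents that add atoms: none
Why: bromine–lithium exchange at −78 °C, known for bromostyrenes, outruns addition to the vinyl group and gives an aryllithium chelated by the ortho MOM ether; transmetalation to copper and SN2 alkylation at the primary allylic carbon (γ attack would build a quaternary carbon) then join ring B to the chain with the E alkene intact.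

Step 9
Reactants: 15 2,4,6-trihydroxybenzaldehyde
Product: 16 2-hydroxy-4,6-bis(methoxymethoxy)benzaldehyde
Conditions: MOMCl (2.1 equiv), i-Pr2NEt, CH2Cl2, 0 °C → rt
Reagents that add atoms: chloromethyl methyl ether (MOMCl), COCCl
Why: selective O-alkylation in which the 4-OH and one ortho OH react while the remaining ortho OH, held in a hydrogen bond to the aldehyde, stays free as required for the ortho-quinone methide.

Step 10
Reactants: 16 2-hydroxy-4,6-bis(methoxymethoxy)benzaldehyde; 17 trimethyl orthoformate; 14 triethyl({(6E)-8-[2,3-bis(methoxymethoxy)-5-vinylphenyl]-2,6-dimethyloct-6-en-2-yl}oxy)silane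
Product: 20 (2S,4S)-2-{3,4-bis(methoxymethoxy)-5-[(2E)-3,7-dimethyl-7-(triethylsilyloxy)oct-2-en-1-yl]phenyl}-4-methoxy-5,7-bis(methoxymethoxy)chromane, via dimethyl acetal 18 (not isolated), via O-methyl ortho-quinone methide cation 19 (not isolated)
Conditions: 16 (1.3 equiv), HC(OMe)3 (2 equiv), 3,3'-bis(2,4,6-triisopropylphenyl)-BINOL N-triflylphosphoramide (5 mol%; the antipode that gives the 2S product), 5 Å MS, toluene, −20 °C; Et3N quench
Reagents that add atoms: trimethyl orthoformate 17, COC(OC)OC (supplies the C4 methoxy group)
Why: Proposed new method: the acid converts 16 and 17 by way of acetal 18 into the O-methyl oxocarbenium ion 19, the protonated form of an ortho-quinone methide, held as a contact ion pair with the phosphoramide anion hydrogen-bonded to the free phenol; the CH2 terminus of styrene 14 then attacks the cationic carbon (C3–C4) and the phenolic oxygen captures the developing benzylic cation (O1–C2). Ring C closes by an asynchronous inverse-demand hetero-[4+2] cycloaddition between the four-atom O1–C8a–C4a–C4 heterodiene and the two-atom C2–C3 alkene. The closest known reactions are the racemic Lewis acid-catalysed three-component chroman synthesis from salicylaldehydes, orthoformates and styrenes, the N-triflylphosphoramide-catalysed enantioselective [4+2] of ortho-quinone methides with unfunctionalised styrenes, and the chiral acid-catalysed intramolecular cycloaddition of salicylaldehyde-derived alkoxy ortho-quinone methides; an intermolecular styrene with an alkoxy ortho-quinone methide under a chiral anion is the untested combination. C2 is controlled by the catalyst: the anion blocks one face of 19 and an endo approach of ring B is expected, so face selection and endo preference together give 2S with the 4-methoxy group cis (4S), and later reionisation at C4 can only epimerise C4, which is erased in step 12. Regioselectivity follows from the benzylic cation stabilised by the 4'-OMOM group para to the vinyl group, the same donor makes the styrene a better nucleophile than the trisubstituted chain alkene, and Friedel–Crafts attack of 19 on the electron-rich ring A of 16 or 20 is to be held back by the bulk of the catalyst pocket, the low temperature and a quench as soon as 14 is consumed. The MOM acetals and the tertiary TES ether should survive a catalytic acid at −20 °C in toluene with the released methanol taken up by the sieves.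

Step 11
Reactants: 20 (2S,4S)-4-methoxyflavan
Product: 21 (2S)-2-{3,4-bis(methoxymethoxy)-5-[(2E)-3,7-dimethyl-7-(triethylsilyloxy)oct-2-en-1-yl]phenyl}-5,7-bis(methoxymethoxy)chroman-4-ol (C4 epimers)
Conditions: PPTS (cat.), acetone/H2O (9:1), high dilution, rt
Reagents that add atoms: water, O
Why: SN1 solvolysis of a benzylic methyl ether activated by three ortho/para oxygens of ring A, which should exchange OMe for OH under acid too weak to cleave MOM acetals or the tertiary TES ether; C4 becomes a mixture of epimers, which is of no consequence, and C2 is not touched.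

Step 12
Reactants: 21 (2S)-flavan-4-ol (C4 epimers)
Product: 22 (2S)-2-{3,4-bis(methoxymethoxy)-5-[(2E)-3,7-dimethyl-7-(triethylsilyloxy)oct-2-en-1-yl]phenyl}-5,7-bis(methoxymethoxy)chroman-4-one
Conditions: Dess–Martin periodinane, NaHCO3, CH2Cl2, 0 °C → rt
Reagents that add atoms: none
Why: Dess–Martin oxidation of a secondary benzylic alcohol under bicarbonate buffering; both C4 epimers converge on one ketone, and the non-basic medium avoids retro-oxa-Michael ring opening that would racemise C2.

Step 13
Reactants: 22 protected (2S)-flavanone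
Product: 23 Propolin B, (2S)-2-{3,4-dihydroxy-5-[(2E)-7-hydroxy-3,7-dimethyloct-2-en-1-yl]phenyl}-5,7-dihydroxychroman-4-one
Conditions: HCl (1.25 M in MeOH), MeOH/THF, 0 °C → rt
Reagents that add atoms: none
Why: acid-catalysed acetal exchange of the four MOM ethers and methanolysis of the TES ether; flavanones hold C2 under acid, where opening to the chalcone is slow, and room temperature is kept to spare the tertiary alcohol and the trisubstituted alkene next to the 4'-OH.

**Compound list**

1 | 5-bromovanillin (3-bromo-4-hydroxy-5-methoxybenzaldehyde) | COc1cc(C=O)cc(Br)c1O | starting material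
2 | 3-bromo-4,5-dihydroxybenzaldehyde | O=Cc1cc(O)c(O)c(Br)c1 | intermediate
3 | 3-bromo-4,5-bis(methoxymethoxy)benzaldehyde | O=Cc1cc(OCOC)c(OCOC)c(Br)c1 | intermediate
4 | 1-bromo-5-ethenyl-2,3-bis(methoxymethoxy)benzene | C=Cc1cc(OCOC)c(OCOC)c(Br)c1 | intermediate
5 | geranyl acetate, (2E)-3,7-dimethylocta-2,6-dien-1-yl acetate | C/C(=C\COC(C)=O)CCC=C(C)C | starting material
6 | organomercurial acetate (not isolated), (2E)-6-(acetoxymercurio)-7-hydroxy-3,7-dimethyloct-2-en-1-yl acetate, racemic at C6 | C/C(=C\COC(C)=O)CCC([Hg]OC(C)=O)C(C)(C)O | intermediate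
7 | (2E)-7-hydroxy-3,7-dimethyloct-2-en-1-yl acetate | C/C(=C\COC(C)=O)CCCC(C)(C)O | intermediate
8 | (2E)-3,7-dimethyl-7-(triethylsilyloxy)oct-2-en-1-yl acetate | C/C(=C\COC(C)=O)CCCC(C)(C)O[Si](CC)(CC)CC | intermediate
9 | (2E)-3,7-dimethyl-7-(triethylsilyloxy)oct-2-en-1-ol | C/C(=C\CO)CCCC(C)(C)O[Si](CC)(CC)CC | intermediate
10 | allylic mesylate (not isolated), (2E)-3,7-dimethyl-7-(triethylsilyloxy)oct-2-en-1-yl methanesulfonate | C/C(=C\COS(C)(=O)=O)CCCC(C)(C)O[Si](CC)(CC)CC | intermediate
11 | (2E)-1-bromo-3,7-dimethyl-7-(triethylsilyloxy)oct-2-ene | C/C(=C\CBr)CCCC(C)(C)O[Si](CC)(CC)CC | intermediate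
12 | aryllithium (not isolated), [2,3-bis(methoxymethoxy)-5-vinylphenyl]lithium | [Li]c1cc(C=C)cc(OCOC)c1OCOC | intermediate
13 | arylcopper (not isolated), [2,3-bis(methoxymethoxy)-5-vinylphenyl]copper | [Cu]c1cc(C=C)cc(OCOC)c1OCOC | intermediate
14 | triethyl({(6E)-8-[2,3-bis(methoxymethoxy)-5-vinylphenyl]-2,6-dimethyloct-6-en-2-yl}oxy)silane (ring B styrene) | C/C(=C\Cc1cc(C=C)cc(OCOC)c1OCOC)CCCC(C)(C)O[Si](CC)(CC)CC | intermediate
15 | 2,4,6-trihydroxybenzaldehyde | O=Cc1c(O)cc(O)cc1O | starting material
16 | 2-hydroxy-4,6-bis(methoxymethoxy)benzaldehyde | O=Cc1c(O)cc(OCOC)cc1OCOC | intermediate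
17 | trimethyl orthoformate | COC(OC)OC | starting material
18 | dimethyl acetal (not isolated), 2-(dimethoxymethyl)-3,5-bis(methoxymethoxy)phenol | COC(OC)c1c(O)cc(OCOC)cc1OCOC | intermediate
19 | O-methyl ortho-quinone methide cation (not isolated), [2-hydroxy-4,6-bis(methoxymethoxy)phenyl](methoxy)methylium, ion-paired with the catalyst anion | CO[CH+]c1c(O)cc(OCOC)cc1OCOC | intermediate
20 | (2S,4S)-2-{3,4-bis(methoxymethoxy)-5-[(2E)-3,7-dimethyl-7-(triethylsilyloxy)oct-2-en-1-yl]phenyl}-4-methoxy-5,7-bis(methoxymethoxy)chromane (2,4-cis drawn) | C/C(=C\Cc1cc([C@@H]2C[C@H](OC)c3c(OCOC)cc(OCOC)cc3O2)cc(OCOC)c1OCOC)CCCC(C)(C)O[Si](CC)(CC)CC | intermediate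
21 | (2S)-2-{3,4-bis(methoxymethoxy)-5-[(2E)-3,7-dimethyl-7-(triethylsilyloxy)oct-2-en-1-yl]phenyl}-5,7-bis(methoxymethoxy)chroman-4-ol, mixture of C4 epimers | C/C(=C\Cc1cc([C@@H]2CC(O)c3c(OCOC)cc(OCOC)cc3O2)cc(OCOC)c1OCOC)CCCC(C)(C)O[Si](CC)(CC)CC | intermediate
22 | (2S)-2-{3,4-bis(methoxymethoxy)-5-[(2E)-3,7-dimethyl-7-(triethylsilyloxy)oct-2-en-1-yl]phenyl}-5,7-bis(methoxymethoxy)chroman-4-one | C/C(=C\Cc1cc([C@@H]2CC(=O)c3c(OCOC)cc(OCOC)cc3O2)cc(OCOC)c1OCOC)CCCC(C)(C)O[Si](CC)(CC)CC | intermediate
23 | Propolin B, (2S)-2-{3,4-dihydroxy-5-[(2E)-7-hydroxy-3,7-dimethyloct-2-en-1-yl]phenyl}-5,7-dihydroxychroman-4-one | C/C(=C\Cc1cc([C@@H]2CC(=O)c3c(O)cc(O)cc3O2)cc(O)c1O)CCCC(C)(C)O | target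

**Step count**

Total steps: 13. Longest linear sequence: 9 steps (geranyl acetate 5 to 23 through steps 4–8 and 10–13). The ring B branch from 1 runs 8 steps and the ring A branch from 15 runs 5 steps.

**Steps most likely to fail**

1. Step 10 (proposed new method). What may go wrong:
- the ion pair may give poor face selection or poor endo/exo selection, and since both must be high, C2 would then be formed with low enantiomeric purity;
- the cation may alkylate the electron-rich ring A (Friedel–Crafts) or the styrene may oligomerise under acid;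
- MOM groups may be partly lost.

Fallback with known chemistry, setting out from 14, 16 and 17 and coming back at 22: the three components are combined with Sc(OTf)3 (10 mol%) in CH2Cl2 at rt, the racemic Lewis acid three-component chroman synthesis, to give the racemic 4-methoxyflavan F1. PPTS in aqueous acetone then gives the racemic flavan-4-ol F2, and Dess–Martin oxidation the racemic ketone F3. Kinetic resolution of F3 by Noyori-type asymmetric transfer hydrogenation (RuCl(p-cymene)[(R,R)-TsDPEN], HCO2H/Et3N, CH2Cl2, rt, stopped near half conversion) should reduce the 2R ketone to the (2R,4R)-cis-flavan-4-ol F4, which is removed by chromatography. The unreacted 2S ketone is 22, where the route is rejoined.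

2. Step 11. What may go wrong: the C4 cation may lose a C3 proton to give the flav-3-ene, or be captured by ring A of a second molecule (self-condensation), instead of being captured by water.

Fallback, setting out from 20 and coming back at 22, bypassing 21 and step 12: 20 is oxidised directly with DDQ in CH2Cl2/pH 7 buffer at 0 °C. Hydride abstraction at the doubly activated C4–H, addition of water and collapse of the methyl hemiketal should give the ketone, as in the oxidative cleavage of electron-rich benzylic ethers and the C4 oxidation of 5,7-dialkoxyflavans. No new isolated compound arises.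

3. Step 13. What may go wrong: MOM cleavage may be incomplete at room temperature and call for stronger acid or heat. Under those conditions the chain alkene can be protonated and captured by the neighbouring 4'-OH (chroman formation), and the tertiary alcohol can ionise.

Fallback, setting out from 22 and coming back at 23: 22 is treated with TESOTf and 2,2'-bipyridyl in CH2Cl2 at 0 °C → rt, which exchanges aromatic MOM ethers for aryl silyl ethers without a protic acid and should give the pentakis(triethylsilyl) ether F5. All five silyl groups are then removed with HF·pyridine buffered with pyridine in THF at 0 °C to give 23.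

**Further compounds**

F1 | step 10 | racemic 2-{3,4-bis(methoxymethoxy)-5-[(2E)-3,7-dimethyl-7-(triethylsilyloxy)oct-2-en-1-yl]phenyl}-4-methoxy-5,7-bis(methoxymethoxy)chromane | C/C(=C\Cc1cc(C2CC(OC)c3c(OCOC)cc(OCOC)cc3O2)cc(OCOC)c1OCOC)CCCC(C)(C)O[Si](CC)(CC)CC
F2 | step 10 | racemic 2-{3,4-bis(methoxymethoxy)-5-[(2E)-3,7-dimethyl-7-(triethylsilyloxy)oct-2-en-1-yl]phenyl}-5,7-bis(methoxymethoxy)chroman-4-ol | C/C(=C\Cc1cc(C2CC(O)c3c(OCOC)cc(OCOC)cc3O2)cc(OCOC)c1OCOC)CCCC(C)(C)O[Si](CC)(CC)CC
F3 | step 10 | racemic 2-{3,4-bis(methoxymethoxy)-5-[(2E)-3,7-dimethyl-7-(triethylsilyloxy)oct-2-en-1-yl]phenyl}-5,7-bis(methoxymethoxy)chroman-4-one | C/C(=C\Cc1cc(C2CC(=O)c3c(OCOC)cc(OCOC)cc3O2)cc(OCOC)c1OCOC)CCCC(C)(C)O[Si](CC)(CC)CC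
F4 | step 10 | (2R,4R)-2-{3,4-bis(methoxymethoxy)-5-[(2E)-3,7-dimethyl-7-(triethylsilyloxy)oct-2-en-1-yl]phenyl}-5,7-bis(methoxymethoxy)chroman-4-ol | C/C(=C\Cc1cc([C@H]2C[C@@H](O)c3c(OCOC)cc(OCOC)cc3O2)cc(OCOC)c1OCOC)CCCC(C)(C)O[Si](CC)(CC)CC
F0 | step 11 | none | none
F5 | step 13 | (2S)-2-{5-[(2E)-3,7-dimethyl-7-(triethylsilyloxy)oct-2-en-1-yl]-3,4-bis(triethylsilyloxy)phenyl}-5,7-bis(triethylsilyloxy)chroman-4-one | C/C(=C\Cc1cc([C@@H]2CC(=O)c3c(O[Si](CC)(CC)CC)cc(O[Si](CC)(CC)CC)cc3O2)cc(O[Si](CC)(CC)CC)c1O[Si](CC)(CC)CC)CCCC(C)(C)O[Si](CC)(CC)CC
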